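Cuts, in retrosynthetic order: Si–O at the 4'-phenol; O–CH2 of the C7 prenyl ether; C3=C4 back to a C4 ketone; O1–C2 (retro-oxa-Michael); C5–C6 and C4a–C8a of ring A; last the bond from C4 to its alkyne carbon.
Enabling feature: in ring A, C4a holds the acyl carbon C4, the adjacent C5 holds the arylethyl chain, C7 and C8a hold oxygen, and C6 and C8 hold hydrogen. C4a/C5 can therefore be the sp carbons of an alkynyl ketone, and C6–C7–C8–C8a the chain of an acetoacetate-derived 1,1,3-trioxygenated diene.
Forward joining: raspberry ketone gives a 4-arylbut-1-yne, which is added to 3-methylbut-2-enal and oxidised to the ynone; methyl acetoacetate gives the diene.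
Ring order: the phenol ring is bought, ring A arises by Diels–Alder reaction and aromatisation, and the pyran ring closes next by oxa-Michael addition; prenylation, reduction, dehydration and desilylation follow.
Stereochemistry: the target has no stereocentre and no alkene capable of E/Z isomerism (C3=C4 is cis within its ring); every sp3 centre made on the way is racemic and is erased again.

Key step: step 7

Assumption: the silyl enol ether of methyl acetoacetate is drawn E and the derived diene 1Z although either may form as a mixture of geometric isomers, which is of no consequence because both geometries vanish on the way to ring A; lithium and potassium salts of numbered compounds count as forms of these compounds and carry no number of their own.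

Step 1
Reactants: 1 raspberry ketone [4-(4-hydroxyphenyl)butan-2-one]
Product: 2 silyl ether 4-[4-(triisopropylsilyloxy)phenyl]butan-2-one
Conditions: iPr3SiCl, imidazole, DMF, rt
Reagents that add atoms: chlorotriisopropylsilane, CC(C)[Si](Cl)(C(C)C)C(C)C
Why: Imidazole-promoted silylation of the only OH group gives an aryl triisopropylsilyl ether whose bulk should carry it through amide bases, n-BuLi, dilute acid, carbonate and hydride, while fluoride removes it at the end without touching the acid-sensitive prenyl ether and chromene.

Step 2
Reactants: 2 silyl ether 4-[4-(triisopropylsilyloxy)phenyl]butan-2-one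
Product: 4 alkyne [4-(but-3-yn-1-yl)phenoxy]triisopropylsilane, via enol phosphate 3 (not isolated)
Conditions: LiN(iPr)2 (1.05 equiv), THF, −78 °C; ClP(O)(OEt)2, −78 °C → rt; transfer into LiN(iPr)2 (2.3 equiv), THF, −78 °C → rt; H2O
Reagents that add atoms: diethyl chlorophosphate, CCOP(=O)(Cl)OCC (its atoms are held by 3 only and leave again before 4)
Why: Kinetic deprotonation at the methyl group, O-phosphorylation of the enolate and base-induced β-elimination of diethyl phosphate from 3 make up the established conversion of a methyl ketone into a terminal alkyne by way of its enol phosphate, and the excess amide holds the product as its acetylide so that it cannot drift to the allene.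

Step 3
Reactants: 4 alkyne [4-(but-3-yn-1-yl)phenoxy]triisopropylsilane; 5 prenal (3-methylbut-2-enal)
Product: 6 propargylic alcohol (±)-2-methyl-8-[4-(triisopropylsilyloxy)phenyl]oct-2-en-5-yn-4-ol
Conditions: n-BuLi (1.05 equiv), THF, −78 °C; then 5, −78 → 0 °C; H2O
Reagents that add atoms: none
Why: Lithiation of the terminal alkyne and 1,2-addition of the acetylide to the aldehyde (carbonyl alkynylation) is fast at low temperature and is not diverted to conjugate addition by the β,β-disubstituted enal, and the new carbinol centre is formed racemic and is erased in step 4.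

Step 4
Reactants: 6 propargylic alcohol (±)-2-methyl-8-[4-(triisopropylsilyloxy)phenyl]oct-2-en-5-yn-4-ol
Product: 7 ynone 2-methyl-8-[4-(triisopropylsilyloxy)phenyl]oct-2-en-5-yn-4-one
Conditions: activated MnO2 (excess), CH2Cl2, rt
Reagents that add atoms: none
Why: MnO2 oxidation is selective for an alcohol that is both allylic and propargylic and runs under neutral conditions in which the silyl ether, the triple bond and the trisubstituted alkene are inert.

Step 5
Reactants: 8 methyl acetoacetate
Product: 9 silyl enol ether methyl (2E)-3-(trimethylsilyloxy)but-2-enoate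
Conditions: Me3SiCl, Et3N, hexane, rt; filtration, distillation
Reagents that add atoms: chlorotrimethylsilane, C[Si](C)(C)Cl
Why: O-Silylation of the enol of a β-keto ester with Me3SiCl and Et3N is the standard silyl enol ether synthesis under soft enolisation and masks the ketone so that only the γ-methyl group is left to be deprotonated.

Step 6
Reactants: 9 silyl enol ether methyl (2E)-3-(trimethylsilyloxy)but-2-enoate
Product: 10 diene (1Z)-1-methoxy-1,3-bis(trimethylsilyloxy)buta-1,3-diene
Conditions: LiN(iPr)2, THF, −78 °C; Me3SiCl, −78 → 0 °C; hexane, filtration under Ar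
Reagents that add atoms: chlorotrimethylsilane, C[Si](C)(C)Cl
Why: γ-Deprotonation of the silyloxy crotonate gives the extended ester enolate, whose O-silylation (ketene silyl acetal formation) gives the 1,1,3-trioxygenated diene, which is freed from salts under argon and used at once because it is sensitive to moisture.

Step 7
Reactants: 7 ynone 2-methyl-8-[4-(triisopropylsilyloxy)phenyl]oct-2-en-5-yn-4-one; 10 diene (1Z)-1-methoxy-1,3-bis(trimethylsilyloxy)buta-1,3-diene
Product: 12 resorcinol enone 1-{2,4-dihydroxy-6-[2-(4-triisopropylsilyloxyphenyl)ethyl]phenyl}-3-methylbut-2-en-1-one, via cycloadduct 11 (not isolated)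
Conditions: 10 (3 equiv, in two portions), toluene, 100 °C, sealed tube, Ar; then 0.5 M aq HCl, THF, 0 °C
Reagents that add atoms: none
Why: Heating without Lewis acid brings about a normal-electron-demand Diels–Alder reaction in which the CH2 terminus of 10, made the most nucleophilic diene carbon by the oxygens on C1 and C3, bonds to the electrophilic β-carbon of ynone 7 (C5–C6 of the target) and the ketene acetal carbon bonds to the α-carbon (C4a–C8a), whether in one asynchronous event or by Mukaiyama–Michael addition followed by 6-exo-trig collapse of the allenolate onto the silylated ester carbon, both paths ending in cyclohexa-1,4-diene 11. Cold dilute acid then expels methanol from the mixed ketal carbon and cleaves both O–SiMe3 bonds, and the ring tautomerises irreversibly to the resorcinol, so ring A of 12 is closed as a six-membered carbocycle by intermolecular [4+2] union of a four-carbon and a two-carbon unit. The closest known reaction type is the cycloaddition and aromatisation of 1-alkoxy-1,3-bis(silyloxy)buta-1,3-dienes with acetylenic esters and ketones, which gives 6-substituted 2,4-dihydroxyaryl carbonyl compounds. No lasting stereocentre is created, since the ketal carbon of 11 is racemic and becomes sp2. Regioselectivity is secured by the matched polarisation of the two partners, chemoselectivity for the triple bond over the cross-conjugated alkene by the two methyl groups on the β-carbon of that alkene, and selectivity against carbonyl addition and silyl transfer by the absence of Lewis acid and the non-polar solvent. The aryl triisopropylsilyl ether and the open enone should tolerate the brief acid treatment, and any material that already closes to the chromanone is carried to the same compound in step 8.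

Step 8
Reactants: 12 resorcinol enone 1-{2,4-dihydroxy-6-[2-(4-triisopropylsilyloxyphenyl)ethyl]phenyl}-3-methylbut-2-en-1-one; 13 prenyl bromide (1-bromo-3-methylbut-2-ene)
Product: 15 prenyl ether 2,2-dimethyl-7-(3-methylbut-2-enyloxy)-5-[2-(4-triisopropylsilyloxyphenyl)ethyl]chroman-4-one, via 7-hydroxychromanone 14 (not isolated)
Conditions: K2CO3 (2.5 equiv), dry acetone, reflux until ring closure is complete; then 13 (1.1 equiv), reflux
Reagents that add atoms: none
Why: Carbonate generates the phenoxide ortho to the ketone, which closes the pyranone ring by 6-endo-trig oxa-Michael addition to the β,β-dimethyl enone, and the single phenol that is left (C7–OH, para to the carbonyl and therefore acidic) is then alkylated by SN2 displacement in a Williamson ether synthesis, so that no choice between two hydroxyl groups has to be made.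

Step 9
Reactants: 15 prenyl ether 2,2-dimethyl-7-(3-methylbut-2-enyloxy)-5-[2-(4-triisopropylsilyloxyphenyl)ethyl]chroman-4-one
Product: 16 chromanol (±)-2,2-dimethyl-7-(3-methylbut-2-enyloxy)-5-[2-(4-triisopropylsilyloxyphenyl)ethyl]chroman-4-ol
Conditions: NaBH4, MeOH/THF, 0 °C → rt
Reagents that add atoms: none
Why: Borohydride reduction of a 2,2-dimethylchroman-4-one to the chroman-4-ol is routine, leaves the isolated alkene, both aryl ethers and the silyl ether untouched, and gives a racemic C4 carbinol centre that is erased in step 10.

Step 10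
Reactants: 16 chromanol (±)-2,2-dimethyl-7-(3-methylbut-2-enyloxy)-5-[2-(4-triisopropylsilyloxyphenyl)ethyl]chroman-4-ol
Product: 18 silylated chromene {4-[2-(2,2-dimethyl-7-(3-methylbut-2-enyloxy)-2H-chromen-5-yl)ethyl]phenoxy}triisopropylsilane, via mesylate 17 (not isolated)
Conditions: MsCl (1.3 equiv), Et3N (4 equiv), CH2Cl2, 0 °C → rt
Reagents that add atoms: methanesulfonyl chloride, CS(=O)(=O)Cl (its atoms are held by 17 only and leave again before 18)
Why: Mesylation of a benzylic alcohol whose ring carries oxygen donors ortho and para to the carbinol-bearing carbon gives a sulfonate that loses methanesulfonate at once and sheds a C3 proton to Et3N (sulfonate elimination on the E1/E2 borderline), the only β-hydrogens being those at C3, so the conjugated C3=C4 alkene forms under basic conditions that spare the acid-labile aryl prenyl ether.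

Step 11
Reactants: 18 silylated chromene {4-[2-(2,2-dimethyl-7-(3-methylbut-2-enyloxy)-2H-chromen-5-yl)ethyl]phenoxy}triisopropylsilane
Product: 19 target 4-{2-[2,2-dimethyl-7-(3-methylbut-2-enyloxy)-2H-chromen-5-yl]ethyl}phenol
Conditions: Bu4NF, AcOH (1.1 equiv each), THF, 0 °C
Reagents that add atoms: none
Why: Fluoride attacks silicon and releases the phenoxide (fluoride-mediated desilylation), acetic acid protonates it at once, and neither the prenyl ether nor the 2H-chromene reacts with buffered Bu4NF.

Compound list
1 | 4-(4-hydroxyphenyl)butan-2-one (raspberry ketone) | CC(=O)CCc1ccc(O)cc1 | starting material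
2 | 4-[4-(triisopropylsilyloxy)phenyl]butan-2-one | CC(=O)CCc1ccc(O[Si](C(C)C)(C(C)C)C(C)C)cc1 | intermediate
3 | diethyl 4-[4-(triisopropylsilyloxy)phenyl]but-1-en-2-yl phosphate | C=C(CCc1ccc(O[Si](C(C)C)(C(C)C)C(C)C)cc1)OP(=O)(OCC)OCC | intermediate
4 | [4-(but-3-yn-1-yl)phenoxy]triisopropylsilane | C#CCCc1ccc(O[Si](C(C)C)(C(C)C)C(C)C)cc1 | intermediate
5 | 3-methylbut-2-enal | CC(C)=CC=O | starting material
6 | (±)-2-methyl-8-[4-(triisopropylsilyloxy)phenyl]oct-2-en-5-yn-4-ol (racemic) | CC(C)=CC(O)C#CCCc1ccc(O[Si](C(C)C)(C(C)C)C(C)C)cc1 | intermediate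
7 | 2-methyl-8-[4-(triisopropylsilyloxy)phenyl]oct-2-en-5-yn-4-one | CC(C)=CC(=O)C#CCCc1ccc(O[Si](C(C)C)(C(C)C)C(C)C)cc1 | intermediate
8 | methyl acetoacetate | COC(=O)CC(C)=O | starting material
9 | methyl (2E)-3-(trimethylsilyloxy)but-2-enoate | COC(=O)/C=C(/O[Si](C)(C)C)C | intermediate
10 | (1Z)-1-methoxy-1,3-bis(trimethylsilyloxy)buta-1,3-diene | C=C(O[Si](C)(C)C)/C=C(/OC)O[Si](C)(C)C | intermediate
11 | (±)-1-{6-methoxy-4,6-bis(trimethylsilyloxy)-2-[2-(4-triisopropylsilyloxyphenyl)ethyl]cyclohexa-1,4-dien-1-yl}-3-methylbut-2-en-1-one (racemic) | CC(C)=CC(=O)C1=C(CCc2ccc(O[Si](C(C)C)(C(C)C)C(C)C)cc2)CC(O[Si](C)(C)C)=CC1(OC)O[Si](C)(C)C | intermediate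
12 | 1-{2,4-dihydroxy-6-[2-(4-triisopropylsilyloxyphenyl)ethyl]phenyl}-3-methylbut-2-en-1-one | CC(C)=CC(=O)c1c(O)cc(O)cc1CCc2ccc(O[Si](C(C)C)(C(C)C)C(C)C)cc2 | intermediate
13 | 1-bromo-3-methylbut-2-ene (prenyl bromide) | CC(C)=CCBr | starting material
14 | 7-hydroxy-2,2-dimethyl-5-[2-(4-triisopropylsilyloxyphenyl)ethyl]chroman-4-one | CC1(C)CC(=O)c2c(CCc3ccc(O[Si](C(C)C)(C(C)C)C(C)C)cc3)cc(O)cc2O1 | intermediate
15 | 2,2-dimethyl-7-(3-methylbut-2-enyloxy)-5-[2-(4-triisopropylsilyloxyphenyl)ethyl]chroman-4-one | CC(C)=CCOc1cc(CCc2ccc(O[Si](C(C)C)(C(C)C)C(C)C)cc2)c2c(c1)OC(C)(C)CC2=O | intermediate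
16 | (±)-2,2-dimethyl-7-(3-methylbut-2-enyloxy)-5-[2-(4-triisopropylsilyloxyphenyl)ethyl]chroman-4-ol (racemic) | CC(C)=CCOc1cc(CCc2ccc(O[Si](C(C)C)(C(C)C)C(C)C)cc2)c2c(c1)OC(C)(C)CC2O | intermediate
17 | (±)-2,2-dimethyl-7-(3-methylbut-2-enyloxy)-5-[2-(4-triisopropylsilyloxyphenyl)ethyl]chroman-4-yl methanesulfonate (racemic) | CC(C)=CCOc1cc(CCc2ccc(O[Si](C(C)C)(C(C)C)C(C)C)cc2)c2c(c1)OC(C)(C)CC2OS(C)(=O)=O | intermediate
18 | {4-[2-(2,2-dimethyl-7-(3-methylbut-2-enyloxy)-2H-chromen-5-yl)ethyl]phenoxy}triisopropylsilane | CC(C)=CCOc1cc(CCc2ccc(O[Si](C(C)C)(C(C)C)C(C)C)cc2)c2c(c1)OC(C)(C)C=C2 | intermediate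
19 | 4-{2-[2,2-dimethyl-7-(3-methylbut-2-enyloxy)-2H-chromen-5-yl]ethyl}phenol (CNP0337021.0) | CC(C)=CCOc1cc(CCc2ccc(O)cc2)c2c(c1)OC(C)(C)C=C2 | target

Total step count: 11. Longest linear sequence: 9 (steps 1–4 and 7–11, from raspberry ketone); the diene arm (steps 5 and 6) joins at step 7.

Steps most likely to fail

Step 7.
- **What may go wrong:** The diene may be lost to thermal silyl migration and adventitious hydrolysis faster than it adds to a triple bond that carries an alkyl group on its β-carbon. The union may also stop after the first C–C bond through silyl transfer, after which the chain would close on the ketone by aldol condensation instead of on the ester-level carbon.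
- **Fallback:** It sets out from 7 and keeps the two ring bonds, but changes the diene class and the way of aromatising. Dimedone is bis-silylated (Me3SiOTf, Et3N, Et2O, 0 °C) to 5,5-dimethyl-1,3-bis(trimethylsilyloxy)cyclohexa-1,3-diene F1, a thermally robust diene that is locked s-cis and has no ester carbon, hence no second mode of closure. Heating 7 with it without solvent at 140–160 °C should give the bicyclo[2.2.2]octadiene adduct F2, which under the same conditions extrudes 2-methylpropene by retro-Diels–Alder reaction. This leaves the resorcinol bis(trimethylsilyl) ether F3. Treatment with 0.5 M HCl in THF at 0 °C frees both phenols, and the route is rejoined at 12.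

Step 8.
- **What may go wrong:** Long exposure to carbonate and to the phenoxides it generates may strip or transfer the aryl silyl group, so that the prenyl group is delivered to the wrong oxygen. Ring closure may also be slow because the C7 phenoxide feeds electron density into the enone.
- **Fallback:** It sets out from 12 and avoids base altogether. Catalytic p-TsOH·H2O in toluene at 60 °C closes the pyranone ring by acid-catalysed oxa-Michael addition to give 14, which is now isolated. A Mitsunobu reaction with 3-methylbut-2-en-1-ol (PPh3, DIAD, THF, 0 °C → rt) then etherifies the C7 hydroxyl under neutral conditions, and the route is rejoined at 15. Compounds outside the list: none F0.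

Step 10 (together with the reduction that feeds it).
- **What may go wrong:** Hydride delivery to a ketone that is electron-rich and crowded by the C5 chain may be slow. Ionisation of the very electron-rich benzylic sulfonate may also outrun proton loss, leading to substitution by chloride, ether formation or oligomerisation of the chromene.
- **Fallback:** It sets out from 12 and forms the pyran ring by electrocyclisation instead of elimination.
  - A Mitsunobu reaction with 3-methylbut-2-en-1-ol (PPh3, DIAD, THF) etherifies only the hydroxyl that is not hydrogen-bonded to the ketone, giving 1-{2-hydroxy-4-(3-methylbut-2-enyloxy)-6-[2-(4-triisopropylsilyloxyphenyl)ethyl]phenyl}-3-methylbut-2-en-1-one F4.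
  - Luche reduction (NaBH4, CeCl3·7H2O, MeOH, 0 °C) gives the racemic allylic alcohol 2-(1-hydroxy-3-methylbut-2-enyl)-5-(3-methylbut-2-enyloxy)-3-[2-(4-triisopropylsilyloxyphenyl)ethyl]phenol F5.
  - Gentle warming in toluene (60–80 °C) removes water to give the vinyl ortho-quinone methide F6, which undergoes oxa-6π electrocyclisation, and the route is rejoined at 18.

Further compounds
F1 | step 7 | 5,5-dimethyl-1,3-bis(trimethylsilyloxy)cyclohexa-1,3-diene | CC1(C)CC(O[Si](C)(C)C)=CC(O[Si](C)(C)C)=C1
F2 | step 7 | (±)-1-{8,8-dimethyl-1,5-bis(trimethylsilyloxy)-3-[2-(4-triisopropylsilyloxyphenyl)ethyl]bicyclo[2.2.2]octa-2,5-dien-2-yl}-3-methylbut-2-en-1-one (racemic) | CC(C)=CC(=O)C1=C(CCc2ccc(O[Si](C(C)C)(C(C)C)C(C)C)cc2)C2C(O[Si](C)(C)C)=CC1(O[Si](C)(C)C)CC2(C)C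
F3 | step 7 | 1-{2,4-bis(trimethylsilyloxy)-6-[2-(4-triisopropylsilyloxyphenyl)ethyl]phenyl}-3-methylbut-2-en-1-one | CC(C)=CC(=O)c1c(O[Si](C)(C)C)cc(O[Si](C)(C)C)cc1CCc2ccc(O[Si](C(C)C)(C(C)C)C(C)C)cc2
F0 | step 8 | none | none
F4 | step 10 | 1-{2-hydroxy-4-(3-methylbut-2-enyloxy)-6-[2-(4-triisopropylsilyloxyphenyl)ethyl]phenyl}-3-methylbut-2-en-1-one | CC(C)=CCOc1cc(O)c(C(=O)C=C(C)C)c(CCc2ccc(O[Si](C(C)C)(C(C)C)C(C)C)cc2)c1
F5 | step 10 | (±)-2-(1-hydroxy-3-methylbut-2-enyl)-5-(3-methylbut-2-enyloxy)-3-[2-(4-triisopropylsilyloxyphenyl)ethyl]phenol (racemic) | CC(C)=CCOc1cc(O)c(C(O)C=C(C)C)c(CCc2ccc(O[Si](C(C)C)(C(C)C)C(C)C)cc2)c1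
F6 | step 10 | (6Z)-6-(3-methylbut-2-enylidene)-3-(3-methylbut-2-enyloxy)-5-[2-(4-triisopropylsilyloxyphenyl)ethyl]cyclohexa-2,4-dien-1-one | CC(C)=C/C=C1\C(=O)C=C(OCC=C(C)C)C=C1CCc2ccc(O[Si](C(C)C)(C(C)C)C(C)C)cc2
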